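## The problem

The target 14 is a 2,3-dihydrobenzofuran neolignan. Benzo ring B is fused through C3a and C7a to the dihydrofuran ring (O1, C2, C3). C2 carries the 3,4,5-trimethoxyphenyl ring A, C3 a methyl group, C5 an (E)-prop-1-enyl group and C6 a methoxy group. The only stereocentres are the adjacent C2 and C3, both R, which places ring A and the methyl group trans on the five-membered ring. Trans is the more stable arrangement, so either centre could steer the other, but the absolute configuration must come from a reagent or catalyst because the molecule holds no other stereochemical information. Ring B is a 1,2,4,5-tetrasubstituted benzene whose four different substituents must be placed without regiochemical ambiguity. The (E)-propenyl group is an electron-rich styrene that does not tolerate strong acid, electrophilic oxidants or hydrogenation. The benzylic C2–O bond, activated by the para-methoxy group of ring A, ionises easily, so late steps must not open it. The enabling feature is that C2–C3 with its methyl group is a propene unit arylated at both carbons: ring A at C2 and ring carbon C3a at C3. With boron in place of O1, C2 and C3 are the α- and β-carbons of an (E)-propenylboron compound. An anti 1,2-diarylation of that alkene gives the relative configuration that retentive C–B to C–O exchange and closure at C7a turn into the trans ring.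

## Retrosynthesis

**O1–C7a.** The last bond made is the aryl ether bond, which leads from 14 back to the chloro alcohol 13. The neighbouring cut, O1–C2, would form the benzylic C–O bond at a stereocentre by displacement or ionisation, with inversion or loss of configuration. Cutting at the aromatic carbon leaves every bond to C2 and C3 intact. Compound 13 is acyclic and is simpler by one ring. The forward reaction is a palladium-catalysed intramolecular etherification of an aryl chloride by a secondary alcohol, and it must outrun β-hydride elimination.

**C2–O to C2–B.** The hydroxyl group of 13 is traced to the boronic ester 12. This exchange is chosen because oxidation of a C–B bond proceeds with retention, so the configuration at C2 is decided entirely when the C–B compound is made. The forward reaction only has to leave the propenyl group and the aryl chloride alone.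

**C2–C1′ and C3–C3a.** Compound 12 is cut at both aryl–alkyl bonds at once. This gives the ate complex 11, assembled from the (E)-propenylboronic ester 4 and the aryllithium 10 (from bromide 9), and the aryl bromide 8. Cutting only one of the two bonds would need two separate stereocontrolled events. The double cut sets C2 and C3 in one catalytic step on an achiral alkene, from three pieces of similar size. The forward reaction must deliver four things: aryl migration instead of direct cross-coupling at boron, anti addition across the (E) double bond, face selection by the chiral ligand, and reaction at C–Br before C–Cl.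

**Ring B piece.** The propenyl group of 8 is traced through the carbinol 7 to the aldehyde 6, and the bromine of 6 to the commercial aldehyde 5. In 5 the methoxy, chloro and formyl groups all direct an electrophile to the same carbon. This fixes the 1,2,4,5 pattern of ring B without protecting groups.

**Boron piece.** The ester 4 is the condensation product of the boronic acid 3 and the cis diol 2. The diol comes from the diketone 1 by double methyl addition. The hindered diol is chosen over simpler diols because it is what allows the metallate shift to win in the key step.

## Roads not taken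

**Alternative 1: ring contraction of a flavanone.** The cut is C3–C3a, made by a 1,2-shift. (R)-6-Bromo-7-methoxy-2-(3,4,5-trimethoxyphenyl)chroman-4-one A1 would be treated with PhI(OAc)2 and H2SO4 in trimethyl orthoformate. The enol ether of A1 is attacked at C3 by the iodane, the fused aryl carbon migrates from C4 to C3 as the iodane departs, and C4 leaves the ring as a methyl ester. The product is methyl (2R,3R)-5-bromo-6-methoxy-2-(3,4,5-trimethoxyphenyl)-2,3-dihydrobenzofuran-3-carboxylate A2.

- Merits: O1 is in place from the start, so no late metal-catalysed C–O coupling is needed. The C2 centre of A1 can be set by established asymmetric flavanone syntheses. It steers C3 to the trans ester, which can be corrected further by epimerisation next to the carbonyl.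
- Weak points: the C2 centre of A1 is labile through reversible ring opening by retro-oxa-Michael reaction, and the key step uses strong acid. The oxidant may attack the electron-rich ring A. The propenyl group cannot be present, hence the bromine placeholder. After the key step the ester must be taken down to a methyl group in about three steps without touching the aryl bromide, and a cross-coupling with 3 must follow.
- Comparison: this road is better than the chosen plan in avoiding the late etherification. Against that, the chosen plan forms C3 directly at the methyl oxidation level, carries the propenyl group through the key step, needs two steps after it in place of about four, and never exposes a labile stereocentre to strong acid.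

**Alternative 2: vinylketene benzannulation.** The cuts are C3a–C7a, C6–C7 and C5–C6, so ring B and the dihydrofuran ring are built together. Irradiation of (1R,2R,5E,7E)-3-diazo-1-(ethynyloxy)-2-methyl-1-(3,4,5-trimethoxyphenyl)nona-5,7-dien-4-one A3 would trigger a Wolff rearrangement. The ketene formed from A3 would add across the tethered ethynyl ether in a [2+2] cycloaddition. Four-electron ring opening, six-electron ring closure and tautomerisation would then give (2R,3R)-3-methyl-5-[(E)-prop-1-enyl]-2-(3,4,5-trimethoxyphenyl)-2,3-dihydrobenzofuran-6-ol A4, which needs only O-methylation.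

- Merits: ring B is assembled with complete regiocontrol, and the C6 oxygen emerges as a free phenol ready for methylation.
- Weak points: A3 already contains the C2/C3 diad, so the stereochemical problem is moved into a long synthesis of A3 and not solved. The ethynyl ether of a secondary benzylic alcohol is thermally fragile. The disubstituted diazo carbon is hard to install. The dienone chromophore can isomerise under irradiation and scramble the propenyl geometry. The intramolecular version that closes a five-membered ring has little precedent.
- Comparison: this road is superior only in the regiochemical certainty of ring B. The chosen plan gets that certainty cheaply from one directed bromination and is far shorter.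

**Alternative 3: [4+1] annulation of an ortho-quinone methide with a chiral sulfur ylide.** The cuts are C2–C3 and O1–C2. Cs2CO3 would eliminate sulfinate from 4-bromo-5-methoxy-2-[1-(phenylsulfonyl)ethyl]phenol A5 and deprotonate a chiral sulfonium salt such as (2R,5R)-2,5-dimethyl-1-(3,4,5-trimethoxybenzyl)thiolan-1-ium triflate A6. The ylide carbon of deprotonated A6 adds to the methide carbon of the quinone methide form of A5, and the phenoxide then displaces the sulfide. This closes the ring to (2R,3R)-5-bromo-6-methoxy-3-methyl-2-(3,4,5-trimethoxyphenyl)-2,3-dihydrobenzofuran A7. A cross-coupling of A7 with 3 finishes the synthesis.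

- Merits: this is the shortest road. The key step closes the ring, forms both bonds to C2 and is intrinsically trans-selective.
- Weak points: the quinone methide form of A5 bears a methyl group on the methide carbon and can tautomerise by a 1,5-hydrogen shift to an unreactive styrene. The chiral sulfide is stoichiometric. The enantioselectivity depends on how reversibly the ylide adds, which is hard to predict for an alkyl-substituted methide and an electron-rich benzyl ylide. The propenyl group still needs a separate coupling.
- Comparison: in step count and in ring formation during the key step this road is better. The chosen plan offers a catalytic source of chirality, a mechanism that fixes the relative configuration stereospecifically, and a key step whose substrate class (β-methyl alkenylboron ate complex, aryl electrophile, aryl migrating group) is established.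

Key step: step 6

Assumption: the (Sp,Sp) enantiomer of the MandyPhos ligand Fe[C5H3(PAr2)(CH(NMe2)Ph)]2 (Ar = 3,5-Me2C6H3) is taken to direct palladium to the alkene face that leads to the (1R,2S) ester 12; if the preference is the opposite one, the (Rp,Rp) ligand is used and nothing else in the route changes.

## Route

Step 1
Reactants: 1 acenaphthoquinone (acenaphthylene-1,2-dione)
Product: 2 cis-1,2-dimethylacenaphthene-1,2-diol (meso, (1R,2S)-1,2-dimethyl-1,2-dihydroacenaphthylene-1,2-diol)
Conditions: AlMe3 (excess), toluene, 0 °C to rt; aqueous work-up; recrystallisation
Reagents that add atoms: trimethylaluminium, C[Al](C)C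
Why: Twofold 1,2-addition of methyl to the diketone; after the first addition the bulky aluminium alkoxide shields its own face, so the second methyl should enter anti to it and give the cis (meso) diol, which is purified by crystallisation; no absolute configuration is involved.

Step 2
Reactants: 3 (E)-prop-1-enylboronic acid; 2 cis-1,2-dimethylacenaphthene-1,2-diol
Product: 4 (E)-prop-1-enylboronic ester of diol 2, (6bR,9aS)-6b,9a-dimethyl-8-[(E)-prop-1-enyl]-6b,9a-dihydroacenaphtho[1,2-d][1,3,2]dioxaborole
Conditions: 4 Å molecular sieves, CH2Cl2, rt
Reagents that add atoms: none
Why: Condensation of a boronic acid with a 1,2-diol to a five-membered dioxaborolane, driven by removal of water; only a cis diol can bridge boron, and the alkene geometry is not touched.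

Step 3
Reactants: 5 4-chloro-2-methoxybenzaldehyde
Product: 6 5-bromo-4-chloro-2-methoxybenzaldehyde
Conditions: Br2, AcOH, rt
Reagents that add atoms: bromine, BrBr
Why: Electrophilic aromatic bromination; C5 is para to the methoxy group, ortho to chlorine and meta to the formyl group, so all three substituents direct to it, while the other open position between methoxy and chlorine is crowded.

Step 4
Reactants: 6 5-bromo-4-chloro-2-methoxybenzaldehyde
Product: 7 1-(5-bromo-4-chloro-2-methoxyphenyl)propan-1-ol (racemic)
Conditions: EtMgBr, THF, 0 °C; then aq. NH4Cl
Reagents that add atoms: ethylmagnesium bromide, CC[Mg]Br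
Why: Grignard addition to the aldehyde, which at 0 °C is much faster than halogen–magnesium exchange at the aryl bromide; the carbinol centre is racemic and is removed in step 5.

Step 5
Reactants: 7 1-(5-bromo-4-chloro-2-methoxyphenyl)propan-1-ol
Product: 8 1-bromo-2-chloro-4-methoxy-5-[(E)-prop-1-enyl]benzene
Conditions: TsOH·H2O (cat.), toluene, reflux, Dean–Stark
Reagents that add atoms: none
Why: Acid-catalysed E1 dehydration of a benzylic alcohol with removal of water; the methoxy-stabilised benzylic cation loses a proton to the conjugated alkene under thermodynamic control, which favours the (E) isomer.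

Step 6
Reactants: 9 5-bromo-1,2,3-trimethoxybenzene; 4 (E)-prop-1-enylboronic ester of diol 2; 8 1-bromo-2-chloro-4-methoxy-5-[(E)-prop-1-enyl]benzene
Product: 12 (6bR,9aS)-8-[(1R,2S)-2-{2-chloro-4-methoxy-5-[(E)-prop-1-enyl]phenyl}-1-(3,4,5-trimethoxyphenyl)propyl]-6b,9a-dimethyl-6b,9a-dihydroacenaphtho[1,2-d][1,3,2]dioxaborole, via 3,4,5-trimethoxyphenyllithium 10 (not isolated), via lithium aryl(propenyl)borate complex 11 (not isolated)
Conditions: 9, t-BuLi (2 equiv), Et2O/THF, −78 °C; 4, −78 °C to rt; then 8, Pd(OAc)2 (cat.), (Sp,Sp)-MandyPhos {Fe[C5H3(PAr2)(CH(NMe2)Ph)]2, Ar = 3,5-Me2C6H3} (cat.), NaOTf, THF, 60 °C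
Reagents that add atoms: none
Why: Bromine–lithium exchange on 9 gives 10, which adds to the vacant orbital of boron in 4 to form the four-coordinate ate complex 11. Pd(OAc)2 is reduced in the flask to zerovalent palladium, which inserts into the C–Br bond of 8, and NaOTf exchanges bromide for weakly bound triflate so that the cationic arylpalladium can bind the propenyl π-bond of 11. Binding triggers a 1,2-metallate shift in which the trimethoxyphenyl group moves from boron to the α-carbon on the face opposite to palladium (C2–C1′), and reductive elimination from the resulting alkylpalladium joins the β-carbon to ring B with retention (C3–C3a); this is a direct application of the enantioselective palladium-catalysed conjunctive cross-coupling of β-substituted alkenylboron ate complexes with aryl electrophiles. No ring is closed. The relative configuration of the two new centres follows from the anti addition across the (E) double bond, and their absolute configuration from the chiral bisphosphine on palladium, which selects the alkene face that is bound. The step needs the metallate shift to win over direct boron-to-palladium transfer (Suzuki–Miyaura coupling), which the hindered diol of 2 secures by shielding the boron–oxygen bonds; it needs C–Br to react before C–Cl, which the large intrinsic rate difference in oxidative addition secures; and it needs the propenyl group of 8 to stay out, which holds because a neutral 1,2-disubstituted styrene binds cationic palladium far less well than the electron-rich alkene of the borate.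

Step 7
Reactants: 12 boronic ester from step 6
Product: 13 (1R,2R)-2-{2-chloro-4-methoxy-5-[(E)-prop-1-enyl]phenyl}-1-(3,4,5-trimethoxyphenyl)propan-1-ol
Conditions: 30% H2O2, 3 M aq. NaOH, THF, 0 °C to rt
Reagents that add atoms: hydrogen peroxide, OO
Why: Alkaline peroxide oxidation of a C–B bond; hydroperoxide adds to boron and C2 migrates from boron to oxygen with retention, so the configuration set in step 6 is carried into the alcohol, the electron-rich propenyl group is inert to nucleophilic peroxide, and diol 2 is released for reuse.

Step 8
Reactants: 13 (1R,2R)-2-{2-chloro-4-methoxy-5-[(E)-prop-1-enyl]phenyl}-1-(3,4,5-trimethoxyphenyl)propan-1-ol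
Product: 14 (2R,3R)-6-methoxy-3-methyl-5-[(E)-prop-1-enyl]-2-(3,4,5-trimethoxyphenyl)-2,3-dihydrobenzofuran
Conditions: Pd(OAc)2 (cat.), t-BuXPhos (2-di-tert-butylphosphino-2′,4′,6′-triisopropylbiphenyl), Cs2CO3, toluene, 90 °C
Reagents that add atoms: none
Why: Palladium-catalysed intramolecular C–O coupling (Buchwald-type etherification); zerovalent palladium with the bulky di-tert-butyl biaryl phosphine inserts into the C–Cl bond, the alkoxide binds, and C–O reductive elimination closes the five-membered ring at C7a faster than β-hydride elimination; no bond to C2 or C3 is broken, so the trans (2R,3R) configuration is kept.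

## Compound list

1 | acenaphthoquinone (acenaphthylene-1,2-dione) | O=C1C(=O)c2cccc3cccc1c23 | starting material
2 | cis-1,2-dimethylacenaphthene-1,2-diol (meso) | O[C@]1(C)c2cccc3cccc(c23)[C@]1(C)O | intermediate
3 | (E)-prop-1-enylboronic acid | C/C=C/B(O)O | starting material
4 | (E)-prop-1-enylboronic ester of diol 2, (6bR,9aS)-6b,9a-dimethyl-8-[(E)-prop-1-enyl]-6b,9a-dihydroacenaphtho[1,2-d][1,3,2]dioxaborole | C/C=C/B1O[C@]2(C)c3cccc4cccc(c34)[C@]2(C)O1 | intermediate
5 | 4-chloro-2-methoxybenzaldehyde | COc1cc(Cl)ccc1C=O | starting material
6 | 5-bromo-4-chloro-2-methoxybenzaldehyde | COc1cc(Cl)c(Br)cc1C=O | intermediate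
7 | 1-(5-bromo-4-chloro-2-methoxyphenyl)propan-1-ol (racemic) | CCC(O)c1cc(Br)c(Cl)cc1OC | intermediate
8 | 1-bromo-2-chloro-4-methoxy-5-[(E)-prop-1-enyl]benzene | C/C=C/c1cc(Br)c(Cl)cc1OC | intermediate
9 | 5-bromo-1,2,3-trimethoxybenzene | COc1cc(Br)cc(OC)c1OC | starting material
10 | 3,4,5-trimethoxyphenyllithium | [Li]c1cc(OC)c(OC)c(OC)c1 | intermediate
11 | lithium [(E)-prop-1-enyl](3,4,5-trimethoxyphenyl)borate of diol 2 (ate complex; configuration at boron not specified) | [Li+].C/C=C/[B-]1(c2cc(OC)c(OC)c(OC)c2)O[C@]2(C)c3cccc4cccc(c34)[C@]2(C)O1 | intermediate
12 | (6bR,9aS)-8-[(1R,2S)-2-{2-chloro-4-methoxy-5-[(E)-prop-1-enyl]phenyl}-1-(3,4,5-trimethoxyphenyl)propyl]-6b,9a-dimethyl-6b,9a-dihydroacenaphtho[1,2-d][1,3,2]dioxaborole | B1(O[C@]2(C)c3cccc4cccc(c34)[C@]2(C)O1)[C@@H](c1cc(OC)c(OC)c(OC)c1)[C@@H](c1cc(/C=C/C)c(OC)cc1Cl)C | intermediate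
13 | (1R,2R)-2-{2-chloro-4-methoxy-5-[(E)-prop-1-enyl]phenyl}-1-(3,4,5-trimethoxyphenyl)propan-1-ol | O[C@@H](c1cc(OC)c(OC)c(OC)c1)[C@@H](c1cc(/C=C/C)c(OC)cc1Cl)C | intermediate
14 | (2R,3R)-6-methoxy-3-methyl-5-[(E)-prop-1-enyl]-2-(3,4,5-trimethoxyphenyl)-2,3-dihydrobenzofuran | C/C=C/c1cc2c(cc1OC)O[C@@H](c1cc(OC)c(OC)c(OC)c1)[C@@H]2C | target

## Step count and least certain steps

Total step count: 8. Longest linear sequence: 6 steps (5 → 6 → 7 → 8 → 12 → 13 → 14, steps 3 to 8).

**Step 6 (key step).** The most likely failure is direct transfer of the propenyl or aryl group from boron to palladium, which would give simple cross-coupling products. The ortho-chloro substituent of 8 makes this more likely, because it slows binding of the borate alkene to palladium. Residual bromide can also block the open coordination site, and an ortho-substituted electrophile may lower the face selectivity.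

The fallback sets out from 8 and comes back to the route at 13, without any boron intermediate. Palladium-catalysed α-arylation of commercial 1-(3,4,5-trimethoxyphenyl)propan-1-one with 8 (Pd(OAc)2, Xantphos, NaOt-Bu, toluene, 80 °C; C–Br reacts before C–Cl) should give racemic 2-{2-chloro-4-methoxy-5-[(E)-prop-1-enyl]phenyl}-1-(3,4,5-trimethoxyphenyl)propan-1-one F1. Asymmetric transfer hydrogenation of F1 with dynamic kinetic resolution (RuCl[(R,R)-TsDPEN](p-cymene), HCO2H/Et3N) should then give 13. The centre between carbonyl and ring B epimerises under the amine conditions while the catalyst reduces one enantiomer faster, so both centres are set. The (R,R) catalyst is chosen by analogy with simple aryl alkyl ketones, and the expected relative configuration is the one that closes to the trans ring.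

**Step 8.** The most likely failure is β-hydride elimination from the palladium alkoxide of the secondary benzylic alcohol, which would oxidise the carbinol and reduce the C–Cl bond. Oxidative addition into the electron-rich, ortho-branched aryl chloride may also be slow.

The fallback sets out from 13 and comes back at 14, and avoids a palladium alkoxide. Miyaura borylation of the aryl chloride (Pd2(dba)3, XPhos, B2pin2, KOAc, dioxane, 100 °C) should give (1R,2R)-2-{4-methoxy-5-[(E)-prop-1-enyl]-2-(4,4,5,5-tetramethyl-1,3,2-dioxaborolan-2-yl)phenyl}-1-(3,4,5-trimethoxyphenyl)propan-1-ol F2. Oxidation of the aryl C–B bond (H2O2, aq. NaOH, THF, 0 °C) should give the phenol 2-[(1R,2R)-1-hydroxy-1-(3,4,5-trimethoxyphenyl)propan-2-yl]-5-methoxy-4-[(E)-prop-1-enyl]phenol F3. Mild acid (TsOH cat., CH2Cl2, 0 °C) should ionise the benzylic alcohol of F3, and the phenol closes the ring. In this closure the untouched C3 centre directs ring A trans to the methyl group, which is also the more stable arrangement, giving 14.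

**Step 5.** The most likely failure is incomplete (E) selectivity together with acid-induced dimerisation of the electron-rich styrene as it forms.

The fallback sets out from 6 and comes back at 8, replacing steps 4 and 5. A Julia–Kocienski olefination of aldehyde 6 with 5-(ethylsulfonyl)-1-phenyl-1H-tetrazole (KN(SiMe3)2, DME, −60 °C to rt) should give the (E)-alkene 8 directly under base, with no cationic intermediate and no new isolated compound.

## Further compounds

F1 | step 6 | 2-{2-chloro-4-methoxy-5-[(E)-prop-1-enyl]phenyl}-1-(3,4,5-trimethoxyphenyl)propan-1-one (racemic) | C/C=C/c1cc(C(C)C(=O)c2cc(OC)c(OC)c(OC)c2)c(Cl)cc1OC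
F2 | step 8 | (1R,2R)-2-{4-methoxy-5-[(E)-prop-1-enyl]-2-(4,4,5,5-tetramethyl-1,3,2-dioxaborolan-2-yl)phenyl}-1-(3,4,5-trimethoxyphenyl)propan-1-ol | O[C@@H](c1cc(OC)c(OC)c(OC)c1)[C@@H](c1cc(/C=C/C)c(OC)cc1B1OC(C)(C)C(C)(C)O1)C
F3 | step 8 | 2-[(1R,2R)-1-hydroxy-1-(3,4,5-trimethoxyphenyl)propan-2-yl]-5-methoxy-4-[(E)-prop-1-enyl]phenol | O[C@@H](c1cc(OC)c(OC)c(OC)c1)[C@@H](c1cc(/C=C/C)c(OC)cc1O)C
F0 | step 5 | none | none
A1 | alternative 1 | (R)-6-bromo-7-methoxy-2-(3,4,5-trimethoxyphenyl)chroman-4-one | O=C1C[C@H](c2cc(OC)c(OC)c(OC)c2)Oc2cc(OC)c(Br)cc21
A2 | alternative 1 | methyl (2R,3R)-5-bromo-6-methoxy-2-(3,4,5-trimethoxyphenyl)-2,3-dihydrobenzofuran-3-carboxylate | Brc1cc2c(cc1OC)O[C@@H](c1cc(OC)c(OC)c(OC)c1)[C@@H]2C(=O)OC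
A3 | alternative 2 | (1R,2R,5E,7E)-3-diazo-1-(ethynyloxy)-2-methyl-1-(3,4,5-trimethoxyphenyl)nona-5,7-dien-4-one | C/C=C/C=C/C(=O)C(=[N+]=[N-])[C@@H](C)[C@@H](OC#C)c1cc(OC)c(OC)c(OC)c1
A4 | alternative 2 | (2R,3R)-3-methyl-5-[(E)-prop-1-enyl]-2-(3,4,5-trimethoxyphenyl)-2,3-dihydrobenzofuran-6-ol | C/C=C/c1cc2c(cc1O)O[C@@H](c1cc(OC)c(OC)c(OC)c1)[C@@H]2C
A5 | alternative 3 | 4-bromo-5-methoxy-2-[1-(phenylsulfonyl)ethyl]phenol (racemic) | CC(c1cc(Br)c(OC)cc1O)S(=O)(=O)c1ccccc1
A6 | alternative 3 | (2R,5R)-2,5-dimethyl-1-(3,4,5-trimethoxybenzyl)thiolan-1-ium triflate | C[C@@H]1CC[C@@H](C)[S+]1Cc1cc(OC)c(OC)c(OC)c1.[O-]S(=O)(=O)C(F)(F)F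
A7 | alternative 3 | (2R,3R)-5-bromo-6-methoxy-3-methyl-2-(3,4,5-trimethoxyphenyl)-2,3-dihydrobenzofuran | Brc1cc2c(cc1OC)O[C@@H](c1cc(OC)c(OC)c(OC)c1)[C@@H]2C
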